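- Take the rise of intermediate A between two readings as one straight line, and let its mean slope carry the comparison of Wednesday's flask with Thursday's flask.

| setting | teal | grey | Wednesday's | Thursday's |
|---|---|---|---|---|
| starting material | 6.7 mM | 14 mM | 10 mM | 20 mM |
| remark | run made earlier | run made earlier |  |  |
| time |  |  | 5.0 d | 1.5 d |

| run | time / d | intermediate A / % | product / % |
|---|---|---|---|
| teal | 0.250 | 5 | 1 |
| teal | 0.833 | 16 | 0 |
| teal | 1.25 | 23 | 0 |
| teal | 2.00 | 30 | 2 |
| teal | 3.00 | 33 | 0 |
| teal | 4.00 | 36 | 0 |
| teal | 5.00 | 41 | 1 |
| grey | 0.417 | 12 | 0 |
| grey | 0.625 | 14 | 0 |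
| grey | 0.833 | 14 | 0 |
| grey | 1.25 | 24 | 2 |
| grey | 2.00 | 31 | 0 |
| grey | 3.00 | 35 | 3 |
| grey | 5.00 | 43 | 0 |

(standard deviation of a reading: 1.5 percentage points)

* the flask that ends with the higher amount of intermediate A, in percent of the starting material charged, or "neither" when 2 percentage points or less lies between them (Wednesday's / Thursday's / neither)
* final intermediate A, as a percentage of the starting material charged, in Wednesday's
* final intermediate A, as a percentage of the starting material charged, in Thursday's

- the numbers in the tables scatter with a standard deviation of 1.5 percentage points

- In the first instants of the teal and grey runs, intermediate A climbs quickly, reading 5 % at 0.250 d in the teal run and 12 % at 0.417 d in the grey run, while the highest product reading in either run is 3 %, against a scatter of 1.5 points.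
- In the middle, the teal and grey runs read 23 % and 24 % at 1.25 d, and 41 % and 43 % at 5.00 d, despite charges of 6.7 mM and 14 mM; I read this as first-order behaviour, with percent following time, and I pool them, though Thursday's 20 mM lies beyond both charges.
- The pooled readings, 23.5 % and 42.0 %, give my mean gain g, the rise of intermediate A per day as a fraction of the charge between those two times, 0.0493 d⁻¹.
- Towards the end I check the error of the line: at 3.00 d it stands at 32.1 %, while the two readings average 34.0 %, so the pooled readings stand 1.9 points above the line, a difference read through a scatter of 1.5 points.
- My reckoning puts Wednesday's flask at 42.0 % and Thursday's flask on the line at 24.7 %, and g over the difference in time gives a gap of 17 points, larger than the margin of 2 points.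
- The forecast names Wednesday's, with 42 % for Wednesday's flask and 26 % for Thursday's flask, where my Thursday's figure is 24.7 %: "Time therefore decides the comparison, and Wednesday's flask, with the longer run, ends higher".
- The flasks give Wednesday's, with 40.7 % in Wednesday's flask and 23.8 % in Thursday's flask, a gap of 17 points.

    starting material → intermediate A (k = 2.00 × 10⁻⁴ min⁻¹)
    intermediate A → intermediate B (k = 9.50 × 10⁻⁵ min⁻¹)
    intermediate B → intermediate C (k = 1.20 × 10⁻⁴ min⁻¹)
    intermediate C → product (k = 9.70 × 10⁻⁵ min⁻¹)
    starting material ⇌ dormant form (K = 0.580, k = 6.00 × 10⁻⁴ min⁻¹)

- Thursday's flask read later, at 4.0 d, tests g: the line gives 37.1 %, and that neighbour holds 38.6 % intermediate A, 1.5 points above the line. The forecast's choice gives way to neither where the two flasks lie within 2 points, and this later reading of Thursday's flask brings the gap to Wednesday's flask down from 17 points to 2.1 points.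

Readings and results come from a simulation for substances that don't exist.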